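## Analysis of the target

The target is a cembranolide: a 14-membered carbocycle (C1–C14, cembrane numbering) fused through C1 and C3 to a δ-lactone (C1–C2–C3–O–C16–C15) whose α-carbon C15 carries the C17 methyl. It has seven stereocentres, (1R,3R,4S,7S,11S,12S,15S), in three clusters that cannot relay to one another: the lactone triad C1/C3/C15 with the adjoining tertiary carbinol C4 (methyl C18), the trans-11,12-epoxide (methyl C20 on C12), and the allylic hydroperoxide at C7 beside the C8=C19 exomethylene. On the lactone, the C14 chain on C1 and the C4 substituent on C3 are 1,3-cis and the C15 methyl is 1,2-trans to the C1 chain, so all three substituents are equatorial. The hydroperoxide is destroyed by phosphines, low-valent metals and organometallics and fragments under base, the trisubstituted epoxide is acid-labile, and the lactone sits next to a free tertiary hydroxyl that can take over the acyl group. The difficulty is to set three remote stereo-clusters, close a 14-membered ring, and still introduce the O–O unit at the very end. The strategy rests on one feature of the lactone: if C4 is a ketone, C3 (α to that ketone) and C15 (α to the lactone carbonyl) are both enolisable while C1 is not, and the natural configuration is the all-equatorial, thermodynamically preferred one relative to C1. C1 itself maps onto the stereocentre of (R)-limonene.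

## Retrosynthetic reasoning

**C7–OO bond.** The hydroperoxide of 41 is put in last because no organometallic, reductive or palladium step tolerates it. It is traced to the acid-labile perketal 40 and from there to the (7R)-alcohol 38 through its mesylate 39; substitution at C7 by a peroxide anion with inversion gives the (7S) centre. The forward step must be a clean SN2 at a secondary allylic carbon without harming epoxide or lactone.

**Epoxide.** The 11,12-epoxide of 38 is cut back to the E-olefin of macrocycle 36 (through silyl ethers 37). A reagent-controlled epoxidation by a chiral dioxirane is chosen because no hydroxyl is close enough to direct the oxidant. The C8=C19 olefin is 1,1-disubstituted and flanked by a silyloxy group, so it should be left alone.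

**C10–C11 bond (ring closure).** The ring of 36 is opened between C10 and C11, giving the alkyl iodide/alkenyl iodide 34 (closed through alkylzinc 35). This bond is far from every stereocentre, its formation creates none, and the E geometry is already fixed in the alkenyl iodide, so the cyclisation only has to find the ring.

**C4–C5 bond (fragment union).** Iodide 34 is simplified through 33 and 32 to the tertiary alcohol 31, which is cut at C4–C5 into the acetyl lactone 19 and the arm bromide 29 (as Grignard reagent 30). The cut is convergent and lets the rigid, adjacent C3 centre set C4 by Felkin–Anh/Cornforth control; the arm brings C7 with it.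

**Lactone C3–O–C16 bond with C3 and C15 (key disconnection).** Lactone 19 is opened to the seco acyloin ester 17, in which C3 and C15 are both stereorandom. Nothing has to be controlled on the way to 17, because base closes the ring and then lets both enolisable centres settle against the fixed C1. This removes two asymmetric steps.

**C3–C4 bond.** Acyloin 17 comes from aldehyde 13 and the acetyl anion equivalent 15, made from ethyl vinyl ether 14, with hydrolysis of adduct 16.

**C16 and C11–C12 functionality.** Aldehyde 13 is traced through 12, 11 and 10 to the isopropenyl compound 8: hydroboration and oxidation turn the isopropenyl group into the propionate, with no need for selectivity at C15. The iodoalkene of 8 comes from alkyne 6 by methylalumination–iodination, and 6 from the methyl ketone 4.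

**Ring cleavage of the chiral pool.** Keto acetal 4 is the product of oxidative cleavage of the ring olefin of (R)-limonene 1, which differentiates the two new termini and delivers C1 in the correct absolute configuration.

**Arm.** Bromide 29 is traced through 28, 27 and 26 to enone 25, whose enantioselective reduction sets C7. Enone 25 comes from alcohol 24, which is made from the protected bromobutenol 21 (from 20) and aldehyde 22.

## Alternatives that were turned down

**Alternative 1:** The ring is cut at C9–C10 and traced to a 16-membered macrolactone A1, in which C9 of a C8 ketone carries a carboxyl esterified by the C10 allylic oxygen. In the forward step Pd(PPh3)4 ionises the allylic C–O bond, the β-keto carboxylate loses CO2, and the C8/C9 enolate recombines with the allyl terminus at C10 to give the 14-membered ketone A2.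
- For: the ring is first made by macrolactonisation and then contracted intramolecularly, which is more dependable than a macrocyclic sp3–sp2 coupling. On ring closure this alternative is stronger than the chosen route.
- Against: the enolate can also attack C12; allyl isomerisation can erode the E geometry; and A2 has a ketone beside the C7 silyloxy centre, so enolate equilibration threatens C7 and a hindered methylenation is still needed.
- Comparison: A1 already contains C1, C3, C4 and C15, so this alternative does not solve the lactone triad at all. It also needs β-keto ester assembly, lactonisation, contraction and methylenation, where the chosen route needs iodination and one coupling. The chosen strategy accepts a harder ring closure in exchange for a solution to the stereochemical problem.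

**Alternative 2:** The lactone C3–O bond and both oxiranes are cut at once, leading to the open-chain (3E,11E)-dienoic acid A3. In the forward step KHSO5 with the L-fructose-derived Shi ketone epoxidises both trisubstituted olefins, and the carboxylate opens the 3,4-epoxide at C3 with inversion to give the epoxy hydroxy lactone A4.
- For: C3, C4, C11 and C12 come from one reagent-controlled operation on an acyclic substrate, where this epoxidation is most predictable. It is stronger than the chosen route at C4 (no reliance on Felkin control) and at C11/C12 (no macrocyclic facial bias).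
- Against: C15 must be set beforehand by a separate asymmetric step and cannot be corrected. The opening must go 6-exo at secondary C3 against the electronic preference for tertiary C4. The acid-labile epoxide must then survive fragment union and ring closure, and C7 would be created during that ring closure without a control element.
- Comparison: the chosen route gives up reagent control at C4 and C11/C12 but fixes C3 and C15 from mixtures without any chiral reagent, and keeps the epoxide out of every C–C bond-forming step.

**Alternative 3:** The C3–C4 bond is cut, giving the open-chain keto aldehyde ester A5 with the C3 aldehyde and the C4 methyl ketone at its ends. In the forward step SmI2 (or TiCl3 with Zn–Cu) at high dilution couples the two carbonyls and closes the ring to the 3,4-diol ester A6.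
- For: ring closure and both carbinol centres in one step, with no organozinc macrocyclisation. On step count near the end it is stronger than the chosen route.
- Against: two stereocentres are formed in a macrocyclic ketyl coupling with no identifiable control. The C4 ketyl can add 5-exo to the C8=C19 olefin. Low-valent titanium can deoxygenate to the olefin or cleave the allylic silyl ether. After lactonisation C3 is no longer correctable, and C15 must again be preset.
- Comparison: the chosen route is longer, but each of C3, C15 and C4 has a named control element (thermodynamics, thermodynamics, adjacent-centre induction).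

Key step: step 9

Remark: the SMILES descriptors are taken as the absolute configuration. The L-fructose-derived Shi ketone (from L-sorbose) and 2-methoxypropan-2-yl hydroperoxide (ozonolysis of 2,3-dimethylbut-2-ene in methanol) are treated as reagents made by their standard preparations.

## Route

Step 1
Reactants: 1 (R)-(+)-limonene
Product: 4 (5R)-7,7-dimethoxy-5-(prop-1-en-2-yl)heptan-2-one, via hydroperoxy aldehyde 2 (not isolated), via hydroperoxy acetal 3 (not isolated)
Conditions: O3 (about 1 equiv, Sudan Red 7B end point), CH2Cl2/MeOH, −78 °C; TsOH·H2O (cat.), rt; NaHCO3, then Me2S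
Reagents that add atoms: ozone O=[O+][O-]; methanol CO
Why: Ozonolysis with unsymmetrical (Criegee) work-up: the electron-richer trisubstituted ring olefin should react before the isopropenyl group, methanol traps the ketone oxide as the methoxy hydroperoxide while the free aldehyde is acetalised, and reduction releases the ketone. The stereocentre is untouched and becomes C1.

Step 2
Reactants: 4
Product: 6 (5R)-7,7-dimethoxy-5-(prop-1-en-2-yl)hept-1-yne, via enol phosphate 5 (not isolated)
Conditions: LiN(iPr)2 (1.1 equiv), THF, −78 °C; ClP(O)(OEt)2, −78 °C to rt; LiN(iPr)2 (2.3 equiv), −78 °C to rt; aq NH4Cl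
Reagents that add atoms: none
Why: Ketone-to-alkyne conversion by kinetic enol phosphate formation on the methyl side and base-induced β-elimination; acetal and isopropenyl group are inert to the amide base.

Step 3
Reactants: 6
Product: 8 (1E,5R)-1-iodo-7,7-dimethoxy-2-methyl-5-(prop-1-en-2-yl)hept-1-ene, via alkenylalane 7 (not isolated)
Conditions: AlMe3 (2.5 equiv), Cp2ZrCl2 (0.25 equiv), H2O (1.2 equiv), CH2Cl2, −20 °C; then I2, THF, −20 to 0 °C
Reagents that add atoms: trimethylaluminium C[Al](C)C; iodine II
Why: Negishi zirconium-catalysed carboalumination adds methyl and aluminium syn across the terminal alkyne (methyl to the internal carbon) and iodinolysis retains geometry, giving the E iodoalkene. The water-accelerated low-temperature variant is chosen to keep the acetal's exposure to the Lewis acid short, and the 1,1-disubstituted olefin does not react.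

Step 4
Reactants: 8
Product: 10 (3R,6E)-3-(2,2-dimethoxyethyl)-7-iodo-2,6-dimethylhept-6-en-1-ol (C2 epimers), via alkylborane 9 (not isolated)
Conditions: 9-BBN (1.5 equiv), THF, 0 °C to rt; then 3 M NaOH, 30% H2O2, 0 °C to rt
Reagents that add atoms: hydrogen peroxide OO
Why: Anti-Markovnikov hydroboration–oxidation of the 1,1-disubstituted olefin; the trisubstituted iodoalkene is too hindered and electron-poor for 9-BBN. The new C15 centre is deliberately left as a mixture.

Step 5
Reactants: 10
Product: 11 (3R,6E)-3-(2,2-dimethoxyethyl)-7-iodo-2,6-dimethylhept-6-enal (C2 epimers)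
Conditions: Dess–Martin periodinane, NaHCO3, CH2Cl2, 0 °C to rt
Reagents that add atoms: none
Why: Dess–Martin oxidation under buffered conditions, which spare the acetal and the iodoalkene.

Step 6
Reactants: 11
Product: 12 methyl (3R,6E)-3-(2,2-dimethoxyethyl)-7-iodo-2,6-dimethylhept-6-enoate (C2 epimers)
Conditions: I2, KOH, MeOH, 0 °C
Reagents that add atoms: methanol CO
Why: Oxidative esterification of the aldehyde through its hemiacetal hypoiodite; the basic medium protects the acetal, and epimerisation at C15 is irrelevant.

Step 7
Reactants: 12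
Product: 13 methyl (3R,6E)-7-iodo-2,6-dimethyl-3-(2-oxoethyl)hept-6-enoate (C2 epimers)
Conditions: 1 M HCl, THF, 0 °C to rt
Reagents that add atoms: water O
Why: Acid-catalysed acetal hydrolysis; the methyl ester and the iodoalkene are stable to dilute aqueous acid.

Step 8
Reactants: 13; 14 ethyl vinyl ether
Product: 17 methyl (3R,6E)-3-(2-hydroxy-3-oxobutyl)-7-iodo-2,6-dimethylhept-6-enoate (epimers at C2 and at the carbinol carbon), via 1-ethoxyvinyllithium 15 (not isolated), via enol ether adduct 16 (not isolated)
Conditions: 14 (2 equiv), t-BuLi (1.2 equiv), THF, −78 to 0 °C; then 13, −78 °C; then 1 M HCl, THF, 0 °C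
Reagents that add atoms: water O
Why: 1,2-Addition of an acyl anion equivalent (α-alkoxyvinyllithium) to the aldehyde, which is far more electrophilic than the ester at −78 °C, followed by enol ether hydrolysis to the methyl ketone. Both new and old stereo-mixtures, and any lactone formed early, are carried into step 9.

Step 9
Reactants: 17
Product: 19 (3S,4R,6R)-6-acetyl-4-[(3E)-4-iodo-3-methylbut-3-en-1-yl]-3-methyloxan-2-one, via lactone epimer mixture 18 (not isolated)
Conditions: DBU (1.0 equiv), 4 Å molecular sieves, toluene, 100 °C
Reagents that add atoms: none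
Why: The amidine base first promotes transesterification: the C3 hydroxyl attacks the C16 ester carbonyl and methoxide leaves, closing the δ-lactone in the 6-exo-trig mode, with the sieves removing methanol. In lactone 18 the C3 hydrogen (α to the C4 ketone and bearing the acyloxy group) and the C15 hydrogen (α to the lactone carbonyl) are then removed and returned reversibly, so both centres equilibrate while the non-acidic C1 stays as limonene set it. The closest known reactions are base-catalysed lactonisation of δ-hydroxy esters and base-mediated epimerisation of α-substituted δ-lactones and of α-acyloxy ketones, here run in one operation. C3 is controlled thermodynamically by the 1,3-cis (diequatorial) preference of the acetyl group relative to the C1 chain, and C15 by the 1,2-trans (diequatorial) preference of the methyl group; every other diastereomer must place one substituent axial. The step needs the six-membered lactone to win over the seven-membered isomer reachable by enediol tautomerism or acyl shift, which is secured by the lower strain of the δ-lactone on the secondary oxygen and by the irreversible loss of methanol. No β-leaving group is present at either enolate, so no elimination channel competes, and the weak base should keep aldol chemistry of the methyl ketone slow. Four diastereomers of 17 should therefore converge on 19, and any minor epimer that is separated can be resubmitted to the same conditions.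

Step 10
Reactants: 20 3-bromobut-3-en-1-ol
Product: 21 1-{[(3-bromobut-3-en-1-yl)oxy]methyl}-4-methoxybenzene
Conditions: NaH, 4-methoxybenzyl chloride, Bu4NI (cat.), THF, 0 °C to rt
Reagents that add atoms: 4-methoxybenzyl chloride COc1ccc(CCl)cc1
Why: Williamson etherification; the alkenyl bromide is inert to the alkoxide at this temperature.

Step 11
Reactants: 21; 22 3-[(tert-butyldimethylsilyl)oxy]propanal
Product: 24 rac-1-[(tert-butyldimethylsilyl)oxy]-6-[(4-methoxyphenyl)methoxy]-4-methylidenehexan-3-ol, via alkenyllithium 23 (not isolated)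
Conditions: t-BuLi (2.0 equiv), Et2O, −78 °C; then 22, −78 °C; then H2O
Reagents that add atoms: none
Why: Bromine–lithium exchange and 1,2-addition of the alkenyllithium to the aldehyde form the C7–C8 bond with the exomethylene in place; the racemic carbinol is corrected in steps 12 and 13.

Step 12
Reactants: 24
Product: 25 1-[(tert-butyldimethylsilyl)oxy]-6-[(4-methoxyphenyl)methoxy]-4-methylidenehexan-3-one
Conditions: Dess–Martin periodinane, NaHCO3, CH2Cl2, 0 °C
Reagents that add atoms: none
Why: Dess–Martin oxidation of the allylic alcohol to the α-methylene ketone under neutral conditions, which avoid β-elimination of the silyloxy group.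

Step 13
Reactants: 25
Product: 26 (3R)-1-[(tert-butyldimethylsilyl)oxy]-6-[(4-methoxyphenyl)methoxy]-4-methylidenehexan-3-ol
Conditions: (S)-2-methyl-CBS-oxazaborolidine (0.2 equiv), catecholborane, toluene, −78 °C
Reagents that add atoms: none
Why: Corey–Bakshi–Shibata reduction: the α-branched alkenyl group acts as the large substituent, so the (S)-catalyst should deliver hydride to give the (R)-carbinol (C7), and catecholborane at low temperature avoids hydroboration of the olefin.

Step 14
Reactants: 26
Product: 27 (3R)-1,3-bis[(tert-butyldimethylsilyl)oxy]-6-[(4-methoxyphenyl)methoxy]-4-methylidenehexane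
Conditions: TBSCl, imidazole, DMF, rt
Reagents that add atoms: tert-butyldimethylsilyl chloride CC(C)(C)[Si](C)(C)Cl
Why: Standard silylation of the secondary allylic alcohol; the silyl ether later keeps the C8=C19 olefin deactivated and carries C7 through the organometallic steps.

Step 15
Reactants: 27
Product: 28 (3R)-3-[(tert-butyldimethylsilyl)oxy]-6-[(4-methoxyphenyl)methoxy]-4-methylidenehexan-1-ol
Conditions: HF·pyridine, pyridine, THF, 0 °C
Reagents that add atoms: none
Why: Selective desilylation: the unhindered primary silyl ether is cleaved well before the hindered secondary allylic one under buffered fluoride.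

Step 16
Reactants: 28
Product: 29 {[(3R)-1-bromo-6-[(4-methoxyphenyl)methoxy]-4-methylidenehexan-3-yl]oxy}(tert-butyl)dimethylsilane
Conditions: CBr4, PPh3, imidazole, CH2Cl2, 0 °C
Reagents that add atoms: carbon tetrabromide BrC(Br)(Br)Br
Why: Appel bromination of the primary alcohol under buffered conditions; the stereocentre is two carbons away and is not affected.

Step 17
Reactants: 19; 29
Product: 31 (3S,4R,6R)-6-[(2S,5R)-5-[(tert-butyldimethylsilyl)oxy]-2-hydroxy-8-[(4-methoxyphenyl)methoxy]-6-methylideneoctan-2-yl]-4-[(3E)-4-iodo-3-methylbut-3-en-1-yl]-3-methyloxan-2-one, via Grignard reagent 30 (not isolated)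
Conditions: 29, Mg (BrCH2CH2Br activation), THF, rt to 40 °C; then 19, THF, −78 °C; then aq NH4Cl at −78 °C
Reagents that add atoms: none
Why: Grignard addition to the activated α-acyloxy methyl ketone, which is far more reactive than the lactone at −78 °C. In the Felkin–Anh/Cornforth arrangement the ring C3–O bond lies anti to the incoming nucleophile and attack passes the C3 hydrogen rather than C2, which should give the (4S) carbinol. The lactone carbonyl points away from the ketone, so only the weakly basic ring oxygen could chelate, and a cold quench prevents acyl shift to the new alkoxide.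

Step 18
Reactants: 31
Product: 32 the C4 triethylsilyl ether of 31
Conditions: TESOTf, 2,6-lutidine, CH2Cl2, −78 to 0 °C
Reagents that add atoms: triethylsilyl trifluoromethanesulfonate CC[Si](CC)(CC)OS(=O)(=O)C(F)(F)F
Why: Silylation of the tertiary alcohol with the silyl triflate removes the acidic proton that would quench the alkylzinc of step 21 and blocks acyl migration.

Step 19
Reactants: 32
Product: 33 the C10 primary alcohol (4-methoxybenzyl group removed)
Conditions: DDQ, CH2Cl2/pH 7 buffer, 0 °C
Reagents that add atoms: none
Why: Oxidative cleavage of the 4-methoxybenzyl ether by hydride abstraction; silyl ethers, the iodoalkene and the olefins are inert to the quinone.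

Step 20
Reactants: 33
Product: 34 the C10 primary iodide
Conditions: I2, PPh3, imidazole, CH2Cl2, 0 °C
Reagents that add atoms: iodine II
Why: Appel-type iodination of the only free hydroxyl; the tertiary oxygen is silylated.

Step 21
Reactants: 34
Product: 36 (1R,3R,4S,7R,11E,15S)-7-[(tert-butyldimethylsilyl)oxy]-4-[(triethylsilyl)oxy]cembra-8(19),11-dien-16,3-olide, via alkylzinc iodide 35 (not isolated)
Conditions: Zn dust (activated with BrCH2CH2Br and Me3SiCl), LiCl, THF, 35 °C; then slow addition to Pd(dppf)Cl2 (10 mol%), THF, 55 °C, final about 1 mM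
Reagents that add atoms: none
Why: Zinc inserts into the primary alkyl C–I bond but not into the alkenyl iodide, and intramolecular Negishi coupling then forms C10–C11 with retention of the E geometry. The lactone and silyl ethers are tolerated by the alkylzinc, the bidentate phosphine favours reductive elimination over β-hydride loss, and slow addition keeps the concentration low.

Step 22
Reactants: 36
Product: 37 (1R,3R,4S,7R,11S,12S,15S)-7-[(tert-butyldimethylsilyl)oxy]-11,12-epoxy-4-[(triethylsilyl)oxy]cembr-8(19)-en-16,3-olide
Conditions: L-fructose-derived Shi ketone (0.3 equiv), KHSO5 (as 2KHSO5·KHSO4·K2SO4), K2CO3, Bu4NHSO4, MeCN/CH2(OMe)2, aq Na2B4O7/Na2EDTA buffer (pH 10.5), 0 °C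
Reagents that add atoms: potassium peroxymonosulfate [K+].[O-]S(=O)(=O)OO
Why: Shi epoxidation through a spiro transition state; the L-series ketone is the enantiomer that should give (S,S)-epoxides from E-trisubstituted olefins. The 1,1-disubstituted, silyloxy-flanked C8=C19 olefin is a poor substrate for the dioxirane, and E geometry gives the trans-epoxide.

Step 23
Reactants: 37
Product: 38 (1R,3R,4S,7R,11S,12S,15S)-11,12-epoxy-4,7-dihydroxycembr-8(19)-en-16,3-olide
Conditions: Bu4NF, AcOH (1:1), THF, 0 °C to rt
Reagents that add atoms: none
Why: Fluoride desilylation removes both silyl ethers; buffering with acetic acid keeps the medium too weakly basic for acyl migration or epoxide opening.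

Step 24
Reactants: 38
Product: 40 (1R,3R,4S,7S,11S,12S,15S)-11,12-epoxy-4-hydroxy-7-[(2-methoxypropan-2-yl)peroxy]cembr-8(19)-en-16,3-olide, via mesylate 39 (not isolated)
Conditions: MsCl (1.2 equiv), Et3N, CH2Cl2, −40 °C; solvent exchange; then Me2C(OMe)OOH (3 equiv), CsOH·H2O (2 equiv), DMF, 0 °C
Reagents that add atoms: 2-methoxypropan-2-yl hydroperoxide COC(C)(C)OO
Why: The secondary alcohol is sulfonylated selectively over the tertiary one, and SN2 displacement by the strongly nucleophilic but weakly basic caesium peroxide anion inverts C7 from R to S. The peroxide is used in excess over the base so that no free hydroxide attacks the lactone.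

Step 25
Reactants: 40
Product: 41 (1R,3R,4S,7S,11S,12S,15S)-11,12-epoxy-7-hydroperoxy-4-hydroxycembr-8(19)-en-16,3-olide (target)
Conditions: PPTS (cat.), MeOH, 0 °C
Reagents that add atoms: none
Why: Acid-catalysed transketalisation to methanol cleaves the very labile peroxyketal and frees the hydroperoxide; the mild pyridinium acid at 0 °C should spare the epoxide, for which transannular ether formation with the C4 hydroxyl would need an eight- or nine-membered ring.

## Compound list

1 | (R)-(+)-limonene | CC1=CC[C@@H](CC1)C(C)=C | starting material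
2 | (3R)-6-hydroperoxy-6-methoxy-3-(prop-1-en-2-yl)heptanal (C6 epimers) | C=C(C)[C@H](CCC(C)(OC)OO)CC=O | intermediate
3 | (5R)-2-hydroperoxy-2,7,7-trimethoxy-5-(prop-1-en-2-yl)heptane (C2 epimers) | C=C(C)[C@H](CCC(C)(OC)OO)CC(OC)OC | intermediate
4 | (5R)-7,7-dimethoxy-5-(prop-1-en-2-yl)heptan-2-one | C=C(C)[C@H](CCC(C)=O)CC(OC)OC | intermediate
5 | diethyl (5R)-7,7-dimethoxy-5-(prop-1-en-2-yl)hept-1-en-2-yl phosphate | C=C(C)[C@H](CCC(=C)OP(=O)(OCC)OCC)CC(OC)OC | intermediate
6 | (5R)-7,7-dimethoxy-5-(prop-1-en-2-yl)hept-1-yne | C=C(C)[C@H](CCC#C)CC(OC)OC | intermediate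
7 | [(1E,5R)-7,7-dimethoxy-2-methyl-5-(prop-1-en-2-yl)hept-1-en-1-yl]dimethylalane | C=C(C)[C@H](CC/C(C)=C/[Al](C)C)CC(OC)OC | intermediate
8 | (1E,5R)-1-iodo-7,7-dimethoxy-2-methyl-5-(prop-1-en-2-yl)hept-1-ene | C=C(C)[C@H](CC/C(C)=C/I)CC(OC)OC | intermediate
9 | 9-[(3R,6E)-3-(2,2-dimethoxyethyl)-7-iodo-2,6-dimethylhept-6-en-1-yl]-9-borabicyclo[3.3.1]nonane (C2 epimers) | CC(CB1C2CCCC1CCC2)[C@H](CC/C(C)=C/I)CC(OC)OC | intermediate
10 | (3R,6E)-3-(2,2-dimethoxyethyl)-7-iodo-2,6-dimethylhept-6-en-1-ol (C2 epimers) | OCC(C)[C@H](CC/C(C)=C/I)CC(OC)OC | intermediate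
11 | (3R,6E)-3-(2,2-dimethoxyethyl)-7-iodo-2,6-dimethylhept-6-enal (C2 epimers) | O=CC(C)[C@H](CC/C(C)=C/I)CC(OC)OC | intermediate
12 | methyl (3R,6E)-3-(2,2-dimethoxyethyl)-7-iodo-2,6-dimethylhept-6-enoate (C2 epimers) | COC(=O)C(C)[C@H](CC/C(C)=C/I)CC(OC)OC | intermediate
13 | methyl (3R,6E)-7-iodo-2,6-dimethyl-3-(2-oxoethyl)hept-6-enoate (C2 epimers) | COC(=O)C(C)[C@H](CC/C(C)=C/I)CC=O | intermediate
14 | ethyl vinyl ether | C=COCC | starting material
15 | 1-ethoxyvinyllithium | [Li]C(=C)OCC | intermediate
16 | methyl (3R,6E)-3-(3-ethoxy-2-hydroxybut-3-en-1-yl)-7-iodo-2,6-dimethylhept-6-enoate (epimers) | COC(=O)C(C)[C@H](CC/C(C)=C/I)CC(O)C(=C)OCC | intermediate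
17 | methyl (3R,6E)-3-(2-hydroxy-3-oxobutyl)-7-iodo-2,6-dimethylhept-6-enoate (epimers at C2 and at the carbinol carbon) | COC(=O)C(C)[C@H](CC/C(C)=C/I)CC(O)C(C)=O | intermediate
18 | (4R)-6-acetyl-4-[(3E)-4-iodo-3-methylbut-3-en-1-yl]-3-methyloxan-2-one (epimers at ring C3 and C6) | CC(=O)C1C[C@@H](CC/C(C)=C/I)C(C)C(=O)O1 | intermediate
19 | (3S,4R,6R)-6-acetyl-4-[(3E)-4-iodo-3-methylbut-3-en-1-yl]-3-methyloxan-2-one | CC(=O)[C@H]1C[C@@H](CC/C(C)=C/I)[C@H](C)C(=O)O1 | intermediate
20 | 3-bromobut-3-en-1-ol | C=C(Br)CCO | starting material
21 | 1-{[(3-bromobut-3-en-1-yl)oxy]methyl}-4-methoxybenzene | C=C(Br)CCOCc1ccc(OC)cc1 | intermediate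
22 | 3-[(tert-butyldimethylsilyl)oxy]propanal | O=CCCO[Si](C)(C)C(C)(C)C | starting material
23 | {4-[(4-methoxyphenyl)methoxy]but-1-en-2-yl}lithium | [Li]C(=C)CCOCc1ccc(OC)cc1 | intermediate
24 | rac-1-[(tert-butyldimethylsilyl)oxy]-6-[(4-methoxyphenyl)methoxy]-4-methylidenehexan-3-ol | C=C(CCOCc1ccc(OC)cc1)C(O)CCO[Si](C)(C)C(C)(C)C | intermediate
25 | 1-[(tert-butyldimethylsilyl)oxy]-6-[(4-methoxyphenyl)methoxy]-4-methylidenehexan-3-one | C=C(CCOCc1ccc(OC)cc1)C(=O)CCO[Si](C)(C)C(C)(C)C | intermediate
26 | (3R)-1-[(tert-butyldimethylsilyl)oxy]-6-[(4-methoxyphenyl)methoxy]-4-methylidenehexan-3-ol | C=C(CCOCc1ccc(OC)cc1)[C@H](O)CCO[Si](C)(C)C(C)(C)C | intermediate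
27 | (3R)-1,3-bis[(tert-butyldimethylsilyl)oxy]-6-[(4-methoxyphenyl)methoxy]-4-methylidenehexane | C=C(CCOCc1ccc(OC)cc1)[C@H](O[Si](C)(C)C(C)(C)C)CCO[Si](C)(C)C(C)(C)C | intermediate
28 | (3R)-3-[(tert-butyldimethylsilyl)oxy]-6-[(4-methoxyphenyl)methoxy]-4-methylidenehexan-1-ol | C=C(CCOCc1ccc(OC)cc1)[C@H](O[Si](C)(C)C(C)(C)C)CCO | intermediate
29 | {[(3R)-1-bromo-6-[(4-methoxyphenyl)methoxy]-4-methylidenehexan-3-yl]oxy}(tert-butyl)dimethylsilane | C=C(CCOCc1ccc(OC)cc1)[C@H](O[Si](C)(C)C(C)(C)C)CCBr | intermediate
30 | [(3R)-3-[(tert-butyldimethylsilyl)oxy]-6-[(4-methoxyphenyl)methoxy]-4-methylidenehexyl]magnesium bromide | C=C(CCOCc1ccc(OC)cc1)[C@H](O[Si](C)(C)C(C)(C)C)CC[Mg]Br | intermediate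
31 | (3S,4R,6R)-6-[(2S,5R)-5-[(tert-butyldimethylsilyl)oxy]-2-hydroxy-8-[(4-methoxyphenyl)methoxy]-6-methylideneoctan-2-yl]-4-[(3E)-4-iodo-3-methylbut-3-en-1-yl]-3-methyloxan-2-one | I/C=C(C)/CC[C@@H]1C[C@@H](OC(=O)[C@H]1C)[C@@](C)(O)CC[C@@H](O[Si](C)(C)C(C)(C)C)C(=C)CCOCc1ccc(OC)cc1 | intermediate
32 | triethylsilyl ether of 31 at the tertiary (C4) oxygen | I/C=C(C)/CC[C@@H]1C[C@@H](OC(=O)[C@H]1C)[C@@](C)(O[Si](CC)(CC)CC)CC[C@@H](O[Si](C)(C)C(C)(C)C)C(=C)CCOCc1ccc(OC)cc1 | intermediate
33 | primary (C10) alcohol from 32 | I/C=C(C)/CC[C@@H]1C[C@@H](OC(=O)[C@H]1C)[C@@](C)(O[Si](CC)(CC)CC)CC[C@@H](O[Si](C)(C)C(C)(C)C)C(=C)CCO | intermediate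
34 | primary (C10) iodide from 33 | I/C=C(C)/CC[C@@H]1C[C@@H](OC(=O)[C@H]1C)[C@@](C)(O[Si](CC)(CC)CC)CC[C@@H](O[Si](C)(C)C(C)(C)C)C(=C)CCI | intermediate
35 | C10 alkylzinc iodide from 34 | I/C=C(C)/CC[C@@H]1C[C@@H](OC(=O)[C@H]1C)[C@@](C)(O[Si](CC)(CC)CC)CC[C@@H](O[Si](C)(C)C(C)(C)C)C(=C)CC[Zn]I | intermediate
36 | (1R,3R,4S,7R,11E,15S)-7-[(tert-butyldimethylsilyl)oxy]-4-[(triethylsilyl)oxy]cembra-8(19),11-dien-16,3-olide | C=C1CC/C=C(C)/CC[C@@H]2C[C@@H](OC(=O)[C@H]2C)[C@@](C)(O[Si](CC)(CC)CC)CC[C@H]1O[Si](C)(C)C(C)(C)C | intermediate
37 | (1R,3R,4S,7R,11S,12S,15S)-7-[(tert-butyldimethylsilyl)oxy]-11,12-epoxy-4-[(triethylsilyl)oxy]cembr-8(19)-en-16,3-olide | C=C1CC[C@@H]2O[C@@]2(C)CC[C@@H]2C[C@@H](OC(=O)[C@H]2C)[C@@](C)(O[Si](CC)(CC)CC)CC[C@H]1O[Si](C)(C)C(C)(C)C | intermediate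
38 | (1R,3R,4S,7R,11S,12S,15S)-11,12-epoxy-4,7-dihydroxycembr-8(19)-en-16,3-olide | C=C1CC[C@@H]2O[C@@]2(C)CC[C@@H]2C[C@@H](OC(=O)[C@H]2C)[C@@](C)(O)CC[C@H]1O | intermediate
39 | 7-O-methanesulfonate of 38 (7R) | C=C1CC[C@@H]2O[C@@]2(C)CC[C@@H]2C[C@@H](OC(=O)[C@H]2C)[C@@](C)(O)CC[C@H]1OS(C)(=O)=O | intermediate
40 | (1R,3R,4S,7S,11S,12S,15S)-11,12-epoxy-4-hydroxy-7-[(2-methoxypropan-2-yl)peroxy]cembr-8(19)-en-16,3-olide | C=C1CC[C@@H]2O[C@@]2(C)CC[C@@H]2C[C@@H](OC(=O)[C@H]2C)[C@@](C)(O)CC[C@@H]1OOC(C)(C)OC | intermediate
41 | (1R,3R,4S,7S,11S,12S,15S)-11,12-epoxy-7-hydroperoxy-4-hydroxycembr-8(19)-en-16,3-olide (CNP0319766.2) | C=C1CC[C@@H]2O[C@@]2(C)CC[C@@H]2C[C@@H](OC(=O)[C@H]2C)[C@@](C)(O)CC[C@@H]1OO | target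

## Step count and least certain steps

Total: 25 steps. Longest linear sequence: 18 steps (steps 1–9 and 17–25, from limonene); the arm takes steps 10–16.

**Step 9 (key step).** The lactone α-position C15 is much less acidic than C3, so equilibration at C15 may stay incomplete at a temperature where the methyl ketone begins to condense or the free acyloin tautomerises before it has lactonised. Fallback, from 17 back to 19, with the two equilibrations separated:
- DBU at room temperature lactonises and equilibrates only C3, giving the 4,6-cis lactone ketone F1 as a mixture at the methyl-bearing carbon.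
- Ethylene glycol and PPTS in benzene with water removal mask the ketone as the dioxolane lactone F2.
- With only the lactone α-hydrogen left acidic, catalytic KOt-Bu in THF/t-BuOH equilibrates the methyl group to the equatorial ketal lactone F3.
- Dilute aqueous acid then releases 19.

**Step 17.** Delivery of the nucleophile through a magnesium chelate between the ketone and the ring oxygen, or enolisation at C3, may erode or reverse the facial preference at C4, since only an open Felkin–Anh/Cornforth transition state gives 4S. Fallback, from 13 and 29 back to 31, with the roles of methyl and arm exchanged so that the same facial preference gives the other C4 epimer: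
- 2-Lithio-1,3-dithiane is alkylated with 29 to give the arm dithiane F4.
- Its lithio derivative (n-BuLi, THF) adds to aldehyde 13 to give the carbinol F5.
- MeI and CaCO3 in aqueous MeCN unmask the arm acyloin ester F6.
- The DBU funnel of step 9 gives the arm ketone lactone F7.
- MeMgBr at −78 °C then adds to F7 to give 31.

**Step 21.** Intermolecular coupling, protonolysis of the alkylzinc or β-hydride elimination may outrun closure of the 14-membered ring, because transmetalation and reductive elimination must occur in a strained macrocyclic palladacycle. Fallback, from 34 directly to 36: a nickel-catalysed reductive cross-electrophile macrocyclisation (NiBr2(dme), 4,4′-di-tert-butyl-2,2′-bipyridine, Mn powder, NaI, dimethylacetamide, high dilution). It joins the alkyl and alkenyl iodides without a preformed organozinc and without a palladium cycle; no new compound is made on this path (F0).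

**Step 22.** The conformational facial bias of the macrocycle may override the chiral dioxirane, so that oxygen is delivered to the wrong face of the 11,12-olefin. Fallback, from 36 to 37, for the case that the ring steers electrophiles to the face that gives the (11R,12R)-epoxide:
- NBS in aqueous THF lets bromine take that exposed face and water open the bromonium ion anti at the tertiary C12, giving the bromohydrin F8.
- K2CO3 in acetone closes the oxirane with inversion at C11, which places the oxygen on the opposite face.

**Step 24.** Ionisation of the allylic mesylate, attack at the exomethylene terminus (SN2′) or elimination may compete with direct displacement, and the basic peroxide may open the lactone; each erodes the inversion at C7. Fallback, from 39 directly to 41, replacing stereospecific substitution by a correctable one: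
- Anhydrous ethereal H2O2 is added to the cold, Et3N-buffered mesylate solution, giving the free hydroperoxide in one step with no base-mediated stage and no acid step.
- Any (7R)-hydroperoxide F9 formed through ionisation is a diastereomer of 41 and is separated.
- F9 is reduced with PPh3 to 38 and re-enters step 24.

## Further compounds

F1 | step 9 | (4R,6R)-6-acetyl-4-[(3E)-4-iodo-3-methylbut-3-en-1-yl]-3-methyloxan-2-one (ring C3 epimers) | CC(=O)[C@H]1C[C@@H](CC/C(C)=C/I)C(C)C(=O)O1
F2 | step 9 | (4R,6R)-4-[(3E)-4-iodo-3-methylbut-3-en-1-yl]-3-methyl-6-(2-methyl-1,3-dioxolan-2-yl)oxan-2-one (ring C3 epimers) | CC1(OCCO1)[C@H]1C[C@@H](CC/C(C)=C/I)C(C)C(=O)O1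
F3 | step 9 | (3S,4R,6R)-4-[(3E)-4-iodo-3-methylbut-3-en-1-yl]-3-methyl-6-(2-methyl-1,3-dioxolan-2-yl)oxan-2-one | CC1(OCCO1)[C@H]1C[C@@H](CC/C(C)=C/I)[C@H](C)C(=O)O1
F4 | step 17 | 2-[(3R)-3-[(tert-butyldimethylsilyl)oxy]-6-[(4-methoxyphenyl)methoxy]-4-methylidenehexyl]-1,3-dithiane | C=C(CCOCc1ccc(OC)cc1)[C@H](O[Si](C)(C)C(C)(C)C)CCC1SCCCS1
F5 | step 17 | methyl (3R,6E)-3-{2-hydroxy-2-[2-((3R)-3-[(tert-butyldimethylsilyl)oxy]-6-[(4-methoxyphenyl)methoxy]-4-methylidenehexyl)-1,3-dithian-2-yl]ethyl}-7-iodo-2,6-dimethylhept-6-enoate (epimers) | C=C(CCOCc1ccc(OC)cc1)[C@H](O[Si](C)(C)C(C)(C)C)CCC1(SCCCS1)C(O)C[C@@H](CC/C(C)=C/I)C(C)C(=O)OC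
F6 | step 17 | arm acyloin ester: methyl (3R,6E)-3-[(6R)-6-[(tert-butyldimethylsilyl)oxy]-2-hydroxy-9-[(4-methoxyphenyl)methoxy]-7-methylidene-3-oxononyl]-7-iodo-2,6-dimethylhept-6-enoate (epimers) | C=C(CCOCc1ccc(OC)cc1)[C@H](O[Si](C)(C)C(C)(C)C)CCC(=O)C(O)C[C@@H](CC/C(C)=C/I)C(C)C(=O)OC
F7 | step 17 | (3S,4R,6R)-6-[(4R)-4-[(tert-butyldimethylsilyl)oxy]-7-[(4-methoxyphenyl)methoxy]-5-methylideneheptanoyl]-4-[(3E)-4-iodo-3-methylbut-3-en-1-yl]-3-methyloxan-2-one | C=C(CCOCc1ccc(OC)cc1)[C@H](O[Si](C)(C)C(C)(C)C)CCC(=O)[C@H]1C[C@@H](CC/C(C)=C/I)[C@H](C)C(=O)O1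
F0 | step 21 | none | none
F8 | step 22 | (1R,3R,4S,7R,11R,12S,15S)-11-bromo-7-[(tert-butyldimethylsilyl)oxy]-12-hydroxy-4-[(triethylsilyl)oxy]cembr-8(19)-en-16,3-olide | C=C1CC[C@@H](Br)[C@@](C)(O)CC[C@@H]2C[C@@H](OC(=O)[C@H]2C)[C@@](C)(O[Si](CC)(CC)CC)CC[C@H]1O[Si](C)(C)C(C)(C)C
F9 | step 24 | (1R,3R,4S,7R,11S,12S,15S)-11,12-epoxy-7-hydroperoxy-4-hydroxycembr-8(19)-en-16,3-olide (C7 epimer of the target) | C=C1CC[C@@H]2O[C@@]2(C)CC[C@@H]2C[C@@H](OC(=O)[C@H]2C)[C@@](C)(O)CC[C@H]1OO
A1 | alternative 1 | 16-membered β-keto allylic macrolactone (C9 carboxyl esterified by the C10 oxygen) | O=C1CC(=O)OC/C=C(\C)CC[C@@H]2C[C@@H](OC(=O)[C@H]2C)[C@@](C)(O[Si](CC)(CC)CC)CC[C@@H]1O[Si](C)(C)C(C)(C)C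
A2 | alternative 1 | 14-membered C8 ketone with the E 11,12-olefin | O=C1CC/C=C(\C)CC[C@@H]2C[C@@H](OC(=O)[C@H]2C)[C@@](C)(O[Si](CC)(CC)CC)CC[C@@H]1O[Si](C)(C)C(C)(C)C
A3 | alternative 2 | open-chain (3E,11E)-dienoic acid with the C8 alkenyl bromide and the C7 4-methoxybenzyl ether | C=C(Br)CC/C=C(\C)CC[C@H](C/C=C(\C)CCCOCc1ccc(OC)cc1)[C@H](C)C(=O)O
A4 | alternative 2 | epoxy hydroxy δ-lactone with C3, C4, C11 and C12 set | C=C(Br)CC[C@@H]1O[C@@]1(C)CC[C@@H]1C[C@@H](OC(=O)[C@H]1C)[C@@](C)(O)CCCOCc1ccc(OC)cc1
A5 | alternative 3 | open-chain keto aldehyde ester (C3 aldehyde, C4 methyl ketone) | C=C(CC/C=C(\C)CC[C@H](CC=O)[C@H](C)C(=O)OC)[C@H](CCC(C)=O)O[Si](C)(C)C(C)(C)C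
A6 | alternative 3 | 14-membered 3,4-diol ester | C=C1CC/C=C(\C)CC[C@H](C[C@@H](O)[C@@](C)(O)CC[C@@H]1O[Si](C)(C)C(C)(C)C)[C@H](C)C(=O)OC
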